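The benzene ring of the phthalide is built last, by disconnecting C7–C7a and C3a–C4. The contiguous C4(OH)–C5(O-alkyl)–C6(OMe)–C7(H) edge is the four-carbon ring of squaric acid, and C7a=C3a is the alkene of a preformed furan-2(5H)-one (the lactone ring). In one operation a racemic 4-chloro-3-methoxy-2-alkoxycyclobut-2-enone, whose alkoxy group is the complete acetoxylated farnesyl chain, is cross-coupled with 3-(tributylstannyl)furan-2(5H)-one. The four-membered ring then opens to a dienylketene that closes by 6π electrocyclisation and enolises. The arene thus appears with its three oxygens already differentiated and the C4 hydroxyl free, without protecting groups.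

Key step: step 11

Remark: RO below stands for [(2E,6E)-11-acetoxy-3,7,11-trimethyldodeca-2,6-dien-1-yl]oxy. Commercial farnesol is assumed to be the pure (2E,6E) isomer. Compounds 3, 12, 13, 17 and 19 are racemic, which is immaterial for an achiral target.

Step 1
Reactants: 1 (2E,6E)-farnesol
Product: 2 (2E,6E)-farnesyl acetate
Conditions: Ac2O, pyridine, DMAP (cat.), CH2Cl2, 0 °C to rt
Reagents that add atoms: acetic anhydride, CC(=O)OC(C)=O
Why: Routine DMAP-catalysed O-acylation of the primary allylic alcohol; the acetate also lowers the nucleophilicity of the C2=C3 alkene for step 2 and no stereocentre is formed.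

Step 2
Reactants: 2 (2E,6E)-farnesyl acetate
Product: 3 (2E,6E)-10-bromo-11-hydroxy-3,7,11-trimethyldodeca-2,6-dien-1-yl acetate (racemic)
Conditions: NBS (1.1 equiv), THF/H2O, 0 °C
Reagents that add atoms: N-bromosuccinimide, O=C1CCC(=O)N1Br; water, O
Why: Electrophilic bromohydrin formation with NBS in aqueous THF is selective for the terminal trisubstituted alkene of farnesyl esters (the chain folds in the aqueous medium and the allylic acetate deactivates C2=C3), with water opening the bromonium ion at the tertiary carbon; the C10 stereocentre is racemic and is removed in step 3.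

Step 3
Reactants: 3 the bromohydrin acetate
Product: 4 (2E,6E)-11-hydroxy-3,7,11-trimethyldodeca-2,6-dien-1-yl acetate
Conditions: Bu3SnH (1.2 equiv), AIBN (cat.), toluene, 80 °C
Reagents that add atoms: none
Why: Radical chain hydrodebromination of the secondary bromide; the C10 radical could cyclise onto C6=C7 only in a slow 4-exo or 5-endo mode, so hydrogen transfer from tin wins and the stereocentre disappears.

Step 4
Reactants: 4 the hydroxy acetate
Product: 5 (2E,6E)-3,7,11-trimethyldodeca-2,6-diene-1,11-diyl diacetate
Conditions: Ac2O, Et3N, DMAP, CH2Cl2, rt to 40 °C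
Reagents that add atoms: acetic anhydride, CC(=O)OC(C)=O
Why: DMAP-catalysed acylation is the standard way to acetylate a tertiary alcohol under basic, non-ionising conditions, so no dehydration of the tertiary carbinol is expected.

Step 5
Reactants: 5 the diacetate
Product: 6 (2E,6E)-11-acetoxy-3,7,11-trimethyldodeca-2,6-dien-1-ol
Conditions: K2CO3 (0.3 equiv), MeOH, 0 °C
Reagents that add atoms: none
Why: Base-catalysed transesterification with methanol cleaves the unhindered primary allylic acetate far faster than the hindered tertiary acetate at 0 °C, and since only acyl–oxygen bonds break both E alkenes are untouched.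

Step 6
Reactants: 7 squaric acid
Product: 8 squaryl dichloride (3,4-dichlorocyclobut-3-ene-1,2-dione)
Conditions: (COCl)2 (2.2 equiv), DMF (cat.), toluene, rt to 50 °C
Reagents that add atoms: oxalyl chloride, O=C(Cl)C(=O)Cl
Why: Vilsmeier-type activation (chloroiminium salt from DMF and oxalyl chloride) converts both vinylogous carboxylic acid hydroxyls into chlorides, the established preparation of the dichloride.

Step 7
Reactants: 6 the side-chain alcohol; 8 squaryl dichloride
Product: 10 sodium salt of the squaric acid mono(side-chain) ester, via chlorosquarate ester 9 (not isolated)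
Conditions: 8 (1.5 equiv), 2,6-lutidine, CH2Cl2, −40 °C, slow addition of 6; then sat. aq. NaHCO3, THF, 0 °C
Reagents that add atoms: water, O; sodium hydrogencarbonate, [Na+].OC([O-])=O
Why: Addition–elimination of the alcohol at the vinylogous acid chloride stops at monosubstitution because the first alkoxy group deactivates the second chloride and the dichloride is in excess; bicarbonate then hydrolyses the remaining chloride of 9 to the resonance-stabilised anion, kept as the salt because the free vinylogous acid is strong enough to ionise the allylic ester and the tertiary acetate, and since only the O–H bond of 6 reacts the alkene geometry is retained.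

Step 8
Reactants: 10 sodium salt of the squaric acid monoester
Product: 12 4-hydroxy-3-methoxy-2-(RO)cyclobut-2-en-1-one (racemic), via hydroxy dionate sodium salt 11 (not isolated)
Conditions: NaBH4, EtOH, −20 to 0 °C; sat. aq. NaHCO3; evaporate; then Me2SO4, DMF, 0 °C
Reagents that add atoms: dimethyl sulfate, COS(=O)(=O)OC
Why: Proposed new method: in the anion of 10 the two carbonyls flanking the alkoxy carbon form a delocalised vinylogous carboxylate that is inert to hydride, so NaBH4 should reduce only the remaining ketone opposite the alkoxy carbon (closest known reaction types: 1,2-reduction of dialkyl squarates to 4-hydroxy-2,3-dialkoxycyclobutenones and borohydride reduction of α-keto carboxylates); the hydroxy dionate 11 is mirror-symmetric, so hard O-methylation with Me2SO4 (known for tetronate-type vinylogous carboxylates) at either oxygen gives the same constitution, racemic at the carbinol carbon, and keeping the medium basic until methylation prevents ketonisation of the dionate, which would move the ring hydrogen.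

Step 9
Reactants: 12 the 4-hydroxycyclobutenone
Product: 13 4-chloro-3-methoxy-2-(RO)cyclobut-2-en-1-one (racemic)
Conditions: PPh3, hexachloroacetone, CH2Cl2, −30 to 0 °C; used at once
Reagents that add atoms: hexachloroacetone, ClC(Cl)(Cl)C(=O)C(Cl)(Cl)Cl
Why: Appel-type chlorination through the alkoxyphosphonium ion with SN2 delivery of chloride runs under neutral conditions at low temperature, which spares the enol ether linkages and the tertiary acetate and avoids the acid-induced collapse of 4-hydroxy-2,3-dialkoxycyclobutenones to cyclobutenediones; the C–Cl centre is racemic and is lost later.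

Step 10
Reactants: 14 methyl 4-hydroxybut-2-ynoate
Product: 16 3-(tributylstannyl)furan-2(5H)-one, via hydroxy stannyl ester 15 (not isolated)
Conditions: Bu3SnH (1.1 equiv), Pd(PPh3)4 (2 mol %), THF, 0 °C to rt
Reagents that add atoms: tributyltin hydride, CCCC[SnH](CCCC)CCCC
Why: Hydrostannation of a 2-ynoate catalysed by zerovalent palladium is a syn addition that places tin on the α-carbon and hydrogen on the β-carbon, so the hydroxymethyl and ester groups of 15 are cis and lactonise spontaneously to the butenolide.

Step 11
Reactants: 13 the 4-chlorocyclobutenone; 16 3-(tributylstannyl)furan-2(5H)-one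
Product: 20 Farnesylemefuranone F, via lactonyl cyclobutenone 17 (not isolated), via dienylketene 18 (not isolated), via cyclohexadienone 19 (not isolated)
Conditions: PdCl2(PhCN)2 (5 mol %), tri(2-furyl)phosphine (10 mol %), CuI (10 mol %), dioxane, 50 °C, then 100 °C; aq. KF work-up
Reagents that add atoms: none
Why: Zerovalent palladium, formed in the flask from divalent PdCl2(PhCN)2, the stannane and tri(2-furyl)phosphine, inserts into the allylic, α-keto C–Cl bond of 13, CuI relays the lactone from tin to palladium, and reductive elimination at the unsubstituted ring carbon forms the C7–C7a bond of 17. On warming, 17 opens by conrotatory 4π electrocyclic cleavage of its C1–C4 bond to dienylketene 18, which closes by thermal disrotatory 6π electrocyclisation (ketene carbon onto the lactone β-carbon, the C3a–C4 bond) to dienone 19 and enolises to phenol 20; the closest known reaction type is the Stille coupling of 4-chlorocyclobutenones with alkenylstannanes followed by electrocyclic ring expansion to phenols (cyclobutenone benzannulation). The only ring closed is the benzene ring, by this 6π electrocyclisation onto the lactone ring already present in 16. The stereocentres of 17 and 19 are racemic, transient and erased on aromatisation, so no stereocontrol is needed. What is needed is coupling at the CH carbon and not at the alkoxy-bearing terminus of the oxocyclobutenyl ligand (favoured by the lower substitution of that carbon and by the conjugated vinylogous ester that results), no cine substitution at the stannane (suppressed by CuI) and ring opening with the lactone turned toward the ketene (the opening is reversible, so the other isomer returns to 17). The positions of the oxygens are already fixed in 13, since the ketene carbon becomes C4–OH, the alkoxy carbon C5, the methoxy carbon C6 and the former C–Cl carbon C7–H, and about 100 °C for a short time keeps the hindered allyl ethers clear of Claisen rearrangement and of allyl transfer to palladium.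

Compound list
1 | (2E,6E)-farnesol | OC/C=C(\C)CC/C=C(\C)CCC=C(C)C | starting material
2 | (2E,6E)-farnesyl acetate | CC(=O)OC/C=C(\C)CC/C=C(\C)CCC=C(C)C | intermediate
3 | (2E,6E)-10-bromo-11-hydroxy-3,7,11-trimethyldodeca-2,6-dien-1-yl acetate (racemic) | CC(=O)OC/C=C(\C)CC/C=C(\C)CCC(Br)C(C)(C)O | intermediate
4 | (2E,6E)-11-hydroxy-3,7,11-trimethyldodeca-2,6-dien-1-yl acetate | CC(=O)OC/C=C(\C)CC/C=C(\C)CCCC(C)(C)O | intermediate
5 | (2E,6E)-3,7,11-trimethyldodeca-2,6-diene-1,11-diyl diacetate | CC(=O)OC/C=C(\C)CC/C=C(\C)CCCC(C)(C)OC(C)=O | intermediate
6 | (2E,6E)-11-acetoxy-3,7,11-trimethyldodeca-2,6-dien-1-ol (side-chain alcohol, ROH) | OC/C=C(\C)CC/C=C(\C)CCCC(C)(C)OC(C)=O | intermediate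
7 | squaric acid (3,4-dihydroxycyclobut-3-ene-1,2-dione) | O=C1C(=O)C(O)=C1O | starting material
8 | squaryl dichloride (3,4-dichlorocyclobut-3-ene-1,2-dione) | O=C1C(=O)C(Cl)=C1Cl | intermediate
9 | 3-chloro-4-(RO)cyclobut-3-ene-1,2-dione | O=C1C(=O)C(Cl)=C1OC/C=C(\C)CC/C=C(\C)CCCC(C)(C)OC(C)=O | intermediate
10 | sodium 2-(RO)-3,4-dioxocyclobut-1-en-1-olate (sodium salt of the squaric acid monoester) | O=C1C(=O)C([O-])=C1OC/C=C(\C)CC/C=C(\C)CCCC(C)(C)OC(C)=O.[Na+] | intermediate
11 | sodium 4-hydroxy-3-oxo-2-(RO)cyclobut-1-en-1-olate (achiral hydroxy dionate) | O=C1C(O)C([O-])=C1OC/C=C(\C)CC/C=C(\C)CCCC(C)(C)OC(C)=O.[Na+] | intermediate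
12 | 4-hydroxy-3-methoxy-2-(RO)cyclobut-2-en-1-one (racemic) | O=C1C(O)C(OC)=C1OC/C=C(\C)CC/C=C(\C)CCCC(C)(C)OC(C)=O | intermediate
13 | 4-chloro-3-methoxy-2-(RO)cyclobut-2-en-1-one (racemic) | O=C1C(Cl)C(OC)=C1OC/C=C(\C)CC/C=C(\C)CCCC(C)(C)OC(C)=O | intermediate
14 | methyl 4-hydroxybut-2-ynoate | COC(=O)C#CCO | starting material
15 | methyl (E)-4-hydroxy-2-(tributylstannyl)but-2-enoate (hydroxymethyl cis to the ester) | COC(=O)/C(=C\CO)[Sn](CCCC)(CCCC)CCCC | intermediate
16 | 3-(tributylstannyl)furan-2(5H)-one | O=C1OCC=C1[Sn](CCCC)(CCCC)CCCC | intermediate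
17 | 3-methoxy-4-(2-oxo-2,5-dihydrofuran-3-yl)-2-(RO)cyclobut-2-en-1-one (racemic) | O=C1C(C2=CCOC2=O)C(OC)=C1OC/C=C(\C)CC/C=C(\C)CCCC(C)(C)OC(C)=O | intermediate
18 | (E)-3-methoxy-4-(2-oxo-2,5-dihydrofuran-3-yl)-2-(RO)buta-1,3-dien-1-one (dienylketene, lactone cis to the ketene carbon) | O=C=C(OC/C=C(\C)CC/C=C(\C)CCCC(C)(C)OC(C)=O)/C(OC)=C\C1=CCOC1=O | intermediate
19 | 6-methoxy-5-(RO)-3,3a-dihydroisobenzofuran-1,4-dione (racemic) | O=C1C(OC/C=C(\C)CC/C=C(\C)CCCC(C)(C)OC(C)=O)=C(OC)C=C2C1COC2=O | intermediate
20 | Farnesylemefuranone F, 4-hydroxy-6-methoxy-5-(RO)isobenzofuran-1(3H)-one | COc1cc2c(c(O)c1OC/C=C(\C)CC/C=C(\C)CCCC(C)(C)OC(C)=O)COC2=O | target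

Total step count: 11. Longest linear sequence: 9 steps (1 to 20 through steps 1–5, 7, 8, 9 and 11).

Steps most likely to fail

Step 8 (reduction and methylation of the monoester anion). Hydride addition may stall on the anionic ring. The hydroxy dionate may also ketonise at the alkoxy-bearing carbon and re-enolise toward the carbinol carbon before it is methylated, which moves the ring hydrogen and scrambles the positions of the two alkoxy groups. C-methylation is a further leak. The fallback uses known chemistry and sets out from 10. O-Methylation of the salt with Me2SO4 in DMF gives the mixed diester 3-methoxy-4-(RO)cyclobut-3-ene-1,2-dione F1. Its 1,2-reduction with LiAlH(OtBu)3 in THF at −78 °C, the standard conversion of dialkyl squarates into 4-hydroxy-2,3-dialkoxycyclobutenones, should give 12 together with its regioisomer 4-hydroxy-2-methoxy-3-(RO)cyclobut-2-en-1-one F2. The slightly less hindered carbonyl next to the methoxy carbon leads to 12. The isomers are separated by chromatography and F2 can be returned to F1 by oxidation with MnO2. The fallback rejoins the route at 12.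

Step 9 (chlorination). The activated C4 oxygen may ionise to the alkoxy-stabilised cyclobutenyl cation instead of being displaced directly. Chloride can then attack the allylic CH2 of the side chain (loss of the chain) or the alkoxy-bearing ring carbon (allylic transposition). The fallback sets out from 12. Acetylation (Ac2O, pyridine, DMAP) gives the far less ionisable 2-methoxy-4-oxo-3-(RO)cyclobut-2-en-1-yl acetate F3. F3 is used directly as the allylic electrophile with 16 (Pd2(dba)3, tri(2-furyl)phosphine, LiCl, CuI, DMF, 50 °C, then 100 °C), a Stille coupling of an allylic acetate. Oxidative addition to zerovalent palladium and chloride exchange lead to the same oxocyclobutenylpalladium chloride as in step 11. The sequence therefore rejoins the route at 17 and ends at 20 without passing through 13.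

Step 11 (coupling and ring expansion). Transfer of the hindered, electron-poor lactone from tin may be slower than decay of the oxocyclobutenylpalladium intermediate. Cine substitution may compete, or closure onto an alkene locked in the five-membered lactone may lag behind side reactions of the ketene. In the fallback the lactone is closed after the arene, setting out from 14. Silylation (TBSCl, imidazole, DMF) gives methyl 4-(tert-butyldimethylsilyloxy)but-2-ynoate F4. Hydrostannation as in step 10 gives methyl (E)-4-(tert-butyldimethylsilyloxy)-2-(tributylstannyl)but-2-enoate F5, an acyclic α-stannyl acrylate of a type well established in CuI-assisted Stille couplings. Coupling with 13 under the conditions of step 11 should pass through methyl (Z)-4-(tert-butyldimethylsilyloxy)-2-[2-methoxy-4-oxo-3-(RO)cyclobut-2-en-1-yl]but-2-enoate F6. It should then give the phenol methyl 2-[(tert-butyldimethylsilyloxy)methyl]-3-hydroxy-5-methoxy-4-(RO)benzoate F7, in which the silyloxymethyl group lies on the outside of the closing triene. Desilylation with HF·pyridine in THF frees the benzylic alcohol, which lactonises onto the neighbouring ester and rejoins the route at 20.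

Further compounds
F1 | step 8 | 3-methoxy-4-(RO)cyclobut-3-ene-1,2-dione | O=C1C(=O)C(OC)=C1OC/C=C(\C)CC/C=C(\C)CCCC(C)(C)OC(C)=O
F2 | step 8 | 4-hydroxy-2-methoxy-3-(RO)cyclobut-2-en-1-one (racemic) | O=C1C(O)C(OC/C=C(\C)CC/C=C(\C)CCCC(C)(C)OC(C)=O)=C1OC
F3 | step 9 | 2-methoxy-4-oxo-3-(RO)cyclobut-2-en-1-yl acetate (racemic) | CC(=O)OC1C(=O)C(OC/C=C(\C)CC/C=C(\C)CCCC(C)(C)OC(C)=O)=C1OC
F4 | step 11 | methyl 4-(tert-butyldimethylsilyloxy)but-2-ynoate | COC(=O)C#CCO[Si](C)(C)C(C)(C)C
F5 | step 11 | methyl (E)-4-(tert-butyldimethylsilyloxy)-2-(tributylstannyl)but-2-enoate | COC(=O)/C(=C\CO[Si](C)(C)C(C)(C)C)[Sn](CCCC)(CCCC)CCCC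
F6 | step 11 | methyl (Z)-4-(tert-butyldimethylsilyloxy)-2-[2-methoxy-4-oxo-3-(RO)cyclobut-2-en-1-yl]but-2-enoate (racemic) | COC(=O)/C(=C\CO[Si](C)(C)C(C)(C)C)C1C(=O)C(OC/C=C(\C)CC/C=C(\C)CCCC(C)(C)OC(C)=O)=C1OC
F7 | step 11 | methyl 2-[(tert-butyldimethylsilyloxy)methyl]-3-hydroxy-5-methoxy-4-(RO)benzoate | COC(=O)c1cc(OC)c(OC/C=C(\C)CC/C=C(\C)CCCC(C)(C)OC(C)=O)c(O)c1CO[Si](C)(C)C(C)(C)C
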